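**Atom labels used throughout.** C1 is the quaternary oxirane carbon that carries C7 (the CH2–OBz carbon). C2 and C3 are the two acetoxy carbons, with C2 next to C1. C4 and C5 are the two carbinol carbons. C6 is the oxirane CH. Sugar locants are always marked as such.

## Analysis of the target

Target 19 is a 7-oxabicyclo[4.1.0]heptane: a cyclohexane ring C1–C6 whose C1–C6 bond is bridged by an oxirane oxygen, with the benzoyloxymethyl carbon C7 on the quaternary carbon C1. All six ring carbons are stereogenic. The oxygens on C2, C3, C4 and C5 alternate faces (2,3-trans, 3,4-trans, 4,5-trans), and the oxirane oxygen is cis to the C2 acetate and trans to the C5 hydroxyl. C2 and C3 are acetylated, C4 and C5 are free, and C7 carries a different ester, so five oxygens have to be told apart in a fixed pattern. The oxirane is acid-sensitive, and the C3 acetate can migrate to the free C4 hydroxyl under base. The C5 hydroxyl, trans to the oxirane oxygen, can attack C6 under base and move the epoxide (Payne type), so the end of the synthesis has to be neutral. The hard parts are a carbocycle branched at a fully substituted stereocentre and six contiguous stereocentres with differentiated oxygens. The strategy rests on one feature: without the oxirane oxygen, C1 is a trisubstituted alkene carbon that bears C7 at the carboxyl level and sits next to the carbinol C2, which is the α-carbon/carbinol pair of a Morita–Baylis–Hillman adduct. In addition, C3–C5 form a D-xylo triad that is available as sugar C4–C2 of a D-glucopyranoside.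

## Retrosynthetic reasoning

**19 to 18.** The last bonds cut are the two benzyl C–O bonds on O4 and O5. Benzyl ethers are chosen for these oxygens because hydrogen on palladium removes them without acid or base, which the epoxide, the three esters and the trans C5 hydroxyl all require. The forward step must leave the oxirane and the benzoate untouched.

**18 to 16 and 17, then 15.** Both acetyl C–O bonds are cut together, back to diol 16 and acetic anhydride 17. Diol 16 comes from 15 by removing a 4-methoxybenzyl group from O3. A separately cleavable ether on O3 and no group on O2 is what encodes "C2/C3 acylated, C4/C5 free". Freeing O3 only after the epoxide is in place lets one acylation serve both positions.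

**15 to 14.** Both C–O bonds of the oxirane are cut, giving the C1=C6 alkene 14. In 14 the C2 hydroxyl is the only free hydroxyl, it is allylic, and it lies on the face the oxirane must occupy, while the C5 benzyloxy group shields the other face. The forward reaction is a hydroxyl-directed epoxidation that sets C1 and C6 together.

**14 to 12 and 13, then 11.** The benzoyl C–O bond at C7 is cut to diol 12 and benzoyl chloride 13, and C7 is taken back to the ester level in 11. C1 then becomes the α-carbon of an enoate with a β-hydroxyl on C2. The forward steps are a 1,2-reduction and an acylation that prefers the primary hydroxyl.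

**11 to 10 (the key cut).** The C1–C2 bond is cut. It is the ring bond that joins the one carbon without an inherited stereocentre (C1) to the one carbon whose oxygen is wanted free (C2). Cutting there opens the ring to the linear enoate aldehyde 10, in which C3, C4 and C5 are sugar stereocentres. The forward reaction has to form the ring, the C1 branch point, the C1=C6 alkene and the C2 carbinol in one operation, and C2 is the only new stereocentre.

**10 to 9, then 7 and 8.** The C1=C6 double bond is cut to the stabilised ylide 8, which supplies C1 and C7, and the lactol 7, whose anomeric carbon becomes C6. The C2 aldehyde is not made by oxidation. It is uncovered by cutting the bond to one extra carbon: diol 9, the direct olefination product of the hexose lactol, loses its terminal carbon on glycol cleavage. This avoids oxidising a hydroxyl next to the C3 stereocentre and avoids any extra protection.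

**7 to 6, 5, 3, then 1, 2 and 4.** The remaining cuts are protecting-group bonds: the 4-methoxybenzyl ether on sugar O4 (ring O3) and the benzyl ethers on sugar O2/O3 (ring O5/O4). A pentopyranose with the same triad offers no handle to tell O4 from O2 and O3, and unmasking a simple glycoside needs acid that a 4-methoxybenzyl ether would not survive. The gluco thioglycoside 1 solves both problems. Its 4,6-diol is tied up as the arylidene acetal 3 (from 2), O2/O3 are benzylated with 4 to give 5, the acetal is opened reductively so that the arylmethyl group stays on O4 (6), and the thioglycoside is hydrolysed without strong acid (7).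

## Alternatives that were turned down

**Alternative 1: enantioselective desymmetrisation of a cyclohexadienone.**
- Disconnection: the C2–O bond, with the ring taken from an arene. The achiral dienone A1, 4-hydroxy-4-(benzoyloxymethyl)cyclohexa-2,5-dienone, would come from the corresponding para-substituted phenol by oxidative dearomatisation.
- Forward key step: an arylboronic acid esterifies the tertiary C1 hydroxyl, and a bifunctional cinchona amine thiourea directs the boron-bound oxygen onto one of the two enantiotopic enone arms. This gives the cis-fused boronate A2.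
- For: it is catalytic and needs no chiral pool. The C7 benzoate is in place from the start. The C1 oxygen is installed at the quaternary carbon cis to the C2 oxygen, exactly as the target needs. On these three points it is stronger than the chosen route, which builds the same relation later by a directed epoxidation and carries C7 as an ester until step 9.
- Against: in A2, C3 is a methylene and C4 a ketone. Oxygen at C3 and C5, the reduction at C4 and the stereocentres C3–C6 must each be introduced separately under substrate control. The C1 oxygen must end as the oxirane bridging to C6, which means oxidising C5=C6 first and then relying on an equilibrium-controlled epoxide migration. Nothing in A2 prepares the C2/C3 versus C4/C5 differentiation.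
- Comparison: the key step is short, but the sequence after it is long and stereochemically open. The chosen route has oxygen on every ring carbon, three stereocentres fixed and the final protecting pattern encoded before the ring is closed.

**Alternative 2: singlet-oxygen cycloaddition across C1 and C4.**
- Disconnection: the C1–O and C4–O bonds, both traced to O2. The precursor is the trans-5,6-dioxygenated cyclohexa-1,3-diene A3 (C2 hydroxyl, C3 silyl ether, C7 benzoate).
- Forward key step: sensitised photooxygenation adds O2 across the diene C1=C6–C5=C4 on the face away from the C3 silyl ether, giving the bicyclic peroxide A4.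
- For: one reagent delivers both the C1 and the C4 oxygen, cis to each other and on the face of the C2 oxygen, and forms the quaternary C1–O bond without an epoxidation. It has the best oxygen economy of all four plans and the shortest sequence on paper, and here it is stronger than the chosen route.
- Against: A3 is itself a single-enantiomer problem, and as a benzene-hydrate-type diene it aromatises easily by losing water or silanol. The ene reaction at the allylic C–H bonds competes with cycloaddition. After A4, C5 and C6 still need oxygen, with C5–O trans to its neighbours and C6–O tied to C1. That requires telling very similar oxygens and epoxide termini apart, and the acetate pattern has no handle.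
- Comparison: the stereochemical problem is moved into the substrate and the selectivity problems are moved to the end. The chosen route keeps every oxygen distinguishable from the sugar stage on.

**Alternative 3: Ramberg–Bäcklund ring contraction.**
- Disconnection: the C1=C6 double bond, traced to a C–S–C bridge in the hexitol-derived thiepane 1,1-dioxide A5.
- Forward key step: in situ α-halogenation (CBr2F2, KOH/Al2O3), 1,3-elimination to the episulfone and loss of SO2 contract the seven-membered ring to the fully protected cyclohexene A6.
- For: the alkene forms exactly between the two former α-carbons, no stereocentre is created or endangered, and C2–C5 all come from the hexitol. As a ring-forming event it is more dependable than an aldol on an epimerisable α-alkoxy aldehyde, and on that point it is stronger than the chosen key step.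
- Against: the C7 branch must be placed on a sulfone α-carbon that has β-alkoxy groups, so α-metalation invites β-elimination. The C2-symmetric heritage pairs C2 with C5 and C3 with C4 (A6 has 4-methoxybenzyl on O2, O5 and O7 and benzyl on O3 and O4). The target pairs C2 with C3 and C4 with C5. All oxygens arrive protected, so no free C2 hydroxyl is available to direct the epoxidation without further selective deprotection.
- Comparison: the ring closure is robust but the protecting-group regrouping afterwards is long. The chosen closure releases exactly the hydroxyl that is needed next and keeps O3 separately addressable.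

Key step: step 7

**Remarks on the chemistry (assumptions).**
- Sugar C2–C4 of a D-glucopyranoside carry the D-xylo triad needed for C5–C3. The glucoside is used instead of the pentose because its 4,6-acetal singles out O4 and its C6 is the carbon that periodate later removes.
- Compounds 9 and 10 are drawn E. A Z fraction need not be removed, because addition of the phosphine to C6 in step 7 erases the alkene geometry.

## Route

Step 1
Reactants: 1 phenyl 1-thio-β-D-glucopyranoside; 2 4-methoxybenzaldehyde dimethyl acetal
Product: 3 phenyl 4,6-O-[(R)-4-methoxybenzylidene]-1-thio-β-D-glucopyranoside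
Conditions: camphor-10-sulfonic acid (cat.), DMF, 60 °C, reduced pressure; Et3N quench
Reagents that add atoms: 4-methoxybenzaldehyde dimethyl acetal (2), COC(OC)c1ccc(OC)cc1
Why: Acid-catalysed transacetalisation under thermodynamic control ties the 4,6-diol into the trans-fused 1,3-dioxane with the aryl group equatorial, leaving O2 and O3 free.

Step 2
Reactants: 3 phenyl 4,6-O-[(R)-4-methoxybenzylidene]-1-thio-β-D-glucopyranoside; 4 benzyl bromide
Product: 5 phenyl 2,3-di-O-benzyl-4,6-O-[(R)-4-methoxybenzylidene]-1-thio-β-D-glucopyranoside
Conditions: NaH, BnBr, Bu4NI (cat.), DMF, 0 °C to rt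
Reagents that add atoms: benzyl bromide (4), BrCc1ccccc1
Why: Williamson etherification of the two remaining hydroxyls; the acetal and the thioglycoside are inert to NaH.

Step 3
Reactants: 5 phenyl 2,3-di-O-benzyl-4,6-O-[(R)-4-methoxybenzylidene]-1-thio-β-D-glucopyranoside
Product: 6 phenyl 2,3-di-O-benzyl-4-O-(4-methoxybenzyl)-1-thio-β-D-glucopyranoside
Conditions: BH3·THF, Bu2BOTf, THF/CH2Cl2, 0 °C; aq. NaHCO3 work-up
Reagents that add atoms: none
Why: Regioselective reductive opening of the arylidene acetal: the boron Lewis acid binds the less hindered O6, the oxocarbenium ion stays on O4 and is reduced by borane, so the 4-methoxybenzyl group ends on O4 and O6 is freed; 0 °C is the temperature at which this sense of opening is the established one.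

Step 4
Reactants: 6 phenyl 2,3-di-O-benzyl-4-O-(4-methoxybenzyl)-1-thio-β-D-glucopyranoside
Product: 7 2,3-di-O-benzyl-4-O-(4-methoxybenzyl)-D-glucopyranose (lactol, anomeric mixture)
Conditions: N-bromosuccinimide, acetone/H2O 9:1, −15 °C, dark; aq. NaHCO3/Na2S2O3 work-up
Reagents that add atoms: water, O
Why: Bromonium activation of sulfur and capture of the oxocarbenium ion by water (thioglycoside hydrolysis); no acid strong enough to cleave the 4-methoxybenzyl ether is involved, which is the reason for using a thioglycoside.

Step 5
Reactants: 7 2,3-di-O-benzyl-4-O-(4-methoxybenzyl)-D-glucopyranose; 8 ethyl (triphenylphosphoranylidene)acetate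
Product: 9 ethyl (2E,4S,5R,6R,7R)-4,5-bis(benzyloxy)-7,8-dihydroxy-6-[(4-methoxybenzyl)oxy]oct-2-enoate
Conditions: Ph3P=CHCO2Et (2.5 equiv), toluene, 80 °C
Reagents that add atoms: ethyl (triphenylphosphoranylidene)acetate (8), CCOC(=O)C=P(c1ccccc1)(c1ccccc1)c1ccccc1
Why: Wittig olefination of the open-chain aldehyde tautomer of the lactol with a stabilised ylide, which joins C6 (the former anomeric carbon) to C1; no base is present, so the freed hydroxyls should not add to the enoate, and the E isomer is expected in toluene.

Step 6
Reactants: 9 ethyl (2E,4S,5R,6R,7R)-4,5-bis(benzyloxy)-7,8-dihydroxy-6-[(4-methoxybenzyl)oxy]oct-2-enoate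
Product: 10 ethyl (2E,4S,5R,6S)-4,5-bis(benzyloxy)-6-[(4-methoxybenzyl)oxy]-7-oxohept-2-enoate
Conditions: NaIO4, THF/pH 7 phosphate buffer, 0 °C to rt; extracted, dried and used at once
Reagents that add atoms: none
Why: Periodate glycol cleavage removes the former sugar C6 and uncovers C2 as the aldehyde under neutral, cold conditions, so the adjacent C3 stereocentre is never exposed to an oxidant or a base.

Step 7
Reactants: 10 ethyl (2E,4S,5R,6S)-4,5-bis(benzyloxy)-6-[(4-methoxybenzyl)oxy]-7-oxohept-2-enoate
Product: 11 ethyl (3S,4R,5R,6S)-3,4-bis(benzyloxy)-6-hydroxy-5-[(4-methoxybenzyl)oxy]cyclohex-1-ene-1-carboxylate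
Conditions: PMe3 (30 mol %), t-AmOH/THF 1:1, 0.02 M, rt, argon
Reagents that add atoms: none
Why: Trimethylphosphine adds reversibly to C6 of the enoate, the phosphonium ester enolate attacks the C2 aldehyde through C1, and alcohol-assisted proton transfer from C1 followed by E1cB loss of the phosphine re-forms C1=C6 inside the new ring and returns the catalyst. The closest known reaction type is the phosphine-catalysed intramolecular Morita–Baylis–Hillman cyclisation of ω-formyl enoates and enones to 6-hydroxycyclohex-1-ene carbonyl compounds. The ring closes in a 6-(enolexo)-exo-trig aldol mode, which Baldwin's rules favour. The one new stereocentre, C2, is controlled by the adjacent C3 centre: in a chair-like array with the C3, C4 and C5 ethers equatorial, the C3–O bond lies anti to the forming C1–C2 bond and the aldehyde oxygen takes the equatorial position, which gives the 2,3-trans carbinol. Because the aldol step is reversible and the proton transfer is slow, the less strained all-equatorial aldolate is expected to be the one carried on to product. The step needs ring closure to win over epimerisation at C3, β-elimination of the C4 benzyloxy group and intermolecular Rauhut–Currier coupling. A small, strongly nucleophilic but weakly basic phosphine, a hindered alcohol as proton shuttle and high dilution should secure this, and the substrate has no free hydroxyl that could add to the enoate.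

Step 8
Reactants: 11 ethyl (3S,4R,5R,6S)-3,4-bis(benzyloxy)-6-hydroxy-5-[(4-methoxybenzyl)oxy]cyclohex-1-ene-1-carboxylate
Product: 12 (1S,4S,5R,6R)-4,5-bis(benzyloxy)-2-(hydroxymethyl)-6-[(4-methoxybenzyl)oxy]cyclohex-2-en-1-ol
Conditions: i-Bu2AlH (4 equiv), CH2Cl2, −78 to −20 °C; aq. KNaC4H4O6 work-up
Reagents that add atoms: none
Why: 1,2-Reduction of the enoate to the allylic alcohol by i-Bu2AlH after the C2 hydroxyl has formed its aluminium alkoxide; conjugate reduction is not expected and the ethers are inert.

Step 9
Reactants: 12 (1S,4S,5R,6R)-4,5-bis(benzyloxy)-2-(hydroxymethyl)-6-[(4-methoxybenzyl)oxy]cyclohex-2-en-1-ol; 13 benzoyl chloride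
Product: 14 [(3S,4R,5R,6S)-3,4-bis(benzyloxy)-6-hydroxy-5-[(4-methoxybenzyl)oxy]cyclohex-1-en-1-yl]methyl benzoate
Conditions: BzCl (1.05 equiv), 2,4,6-trimethylpyridine, CH2Cl2, −40 to −10 °C
Reagents that add atoms: benzoyl chloride (13), O=C(Cl)c1ccccc1
Why: Chemoselective acylation of the primary allylic hydroxyl over the flanked secondary C2 hydroxyl at low temperature with a hindered base; this installs the C7 benzoate of the target.

Step 10
Reactants: 14 [(3S,4R,5R,6S)-3,4-bis(benzyloxy)-6-hydroxy-5-[(4-methoxybenzyl)oxy]cyclohex-1-en-1-yl]methyl benzoate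
Product: 15 [(1R,2R,3R,4S,5R,6S)-4,5-bis(benzyloxy)-2-hydroxy-3-[(4-methoxybenzyl)oxy]-7-oxabicyclo[4.1.0]heptan-1-yl]methyl benzoate
Conditions: mCPBA, NaHCO3, CH2Cl2, 0 °C to rt
Reagents that add atoms: meta-chloroperoxybenzoic acid, OOC(=O)c1cccc(Cl)c1
Why: Hydroxyl-directed (Henbest) peracid epoxidation: the allylic C2 hydroxyl hydrogen-bonds to the peracid and delivers oxygen to its own face of C1=C6, and the C5 benzyloxy group on the opposite face reinforces this sterically. C1 and C6 are set together, with the oxirane cis to the C2 oxygen and trans to the C5 oxygen.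

Step 11
Reactants: 15 [(1R,2R,3R,4S,5R,6S)-4,5-bis(benzyloxy)-2-hydroxy-3-[(4-methoxybenzyl)oxy]-7-oxabicyclo[4.1.0]heptan-1-yl]methyl benzoate
Product: 16 [(1R,2R,3R,4S,5R,6S)-4,5-bis(benzyloxy)-2,3-dihydroxy-7-oxabicyclo[4.1.0]heptan-1-yl]methyl benzoate
Conditions: DDQ, CH2Cl2/pH 7 phosphate buffer 10:1, 0 °C to rt
Reagents that add atoms: none
Why: Oxidative cleavage of the electron-rich 4-methoxybenzyl ether by hydride abstraction and hydrolysis of the resulting oxocarbenium ion; benzyl ethers, esters and the epoxide are not attacked under buffered conditions.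

Step 12
Reactants: 16 [(1R,2R,3R,4S,5R,6S)-4,5-bis(benzyloxy)-2,3-dihydroxy-7-oxabicyclo[4.1.0]heptan-1-yl]methyl benzoate; 17 acetic anhydride
Product: 18 [(1S,2R,3S,4R,5R,6S)-2,3-bis(acetyloxy)-4,5-bis(benzyloxy)-7-oxabicyclo[4.1.0]heptan-1-yl]methyl benzoate
Conditions: Ac2O, pyridine, 4-(dimethylamino)pyridine (cat.), CH2Cl2, 0 °C to rt
Reagents that add atoms: acetic anhydride (17), CC(=O)OC(C)=O
Why: Nucleophile-catalysed acylation of both secondary hydroxyls in one operation; the C2 hydroxyl is cis to the oxirane oxygen and has no backside access to C1, so the mild base cannot trigger epoxide migration.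

Step 13
Reactants: 18 [(1S,2R,3S,4R,5R,6S)-2,3-bis(acetyloxy)-4,5-bis(benzyloxy)-7-oxabicyclo[4.1.0]heptan-1-yl]methyl benzoate
Product: 19 [(1S,2R,3S,4R,5R,6S)-2,3-bis(acetyloxy)-4,5-dihydroxy-7-oxabicyclo[4.1.0]heptan-1-yl]methyl benzoate
Conditions: H2 (1 atm), Pd(OH)2/C, EtOAc, rt
Reagents that add atoms: none
Why: Heterogeneous hydrogenolysis of the two benzyl ethers under neutral conditions; the aliphatic oxirane and the esters are not benzylic C–O bonds and should persist, and the absence of acid and base avoids epoxide opening, epoxide migration and acetyl migration.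

## Compound list

1 | phenyl 1-thio-β-D-glucopyranoside | OC[C@H]1O[C@@H](Sc2ccccc2)[C@H](O)[C@@H](O)[C@@H]1O | starting material
2 | 4-methoxybenzaldehyde dimethyl acetal | COC(OC)c1ccc(OC)cc1 | starting material
3 | phenyl 4,6-O-[(R)-4-methoxybenzylidene]-1-thio-β-D-glucopyranoside | COc1ccc(cc1)[C@@H]1OC[C@H]2O[C@@H](Sc3ccccc3)[C@H](O)[C@@H](O)[C@@H]2O1 | intermediate
4 | benzyl bromide | BrCc1ccccc1 | starting material
5 | phenyl 2,3-di-O-benzyl-4,6-O-[(R)-4-methoxybenzylidene]-1-thio-β-D-glucopyranoside | COc1ccc(cc1)[C@@H]1OC[C@H]2O[C@@H](Sc3ccccc3)[C@H](OCc3ccccc3)[C@@H](OCc3ccccc3)[C@@H]2O1 | intermediate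
6 | phenyl 2,3-di-O-benzyl-4-O-(4-methoxybenzyl)-1-thio-β-D-glucopyranoside | OC[C@H]1O[C@@H](Sc2ccccc2)[C@H](OCc2ccccc2)[C@@H](OCc2ccccc2)[C@@H]1OCc1ccc(OC)cc1 | intermediate
7 | 2,3-di-O-benzyl-4-O-(4-methoxybenzyl)-D-glucopyranose (anomeric mixture) | OC[C@H]1OC(O)[C@H](OCc2ccccc2)[C@@H](OCc2ccccc2)[C@@H]1OCc1ccc(OC)cc1 | intermediate
8 | ethyl (triphenylphosphoranylidene)acetate | CCOC(=O)C=P(c1ccccc1)(c1ccccc1)c1ccccc1 | starting material
9 | ethyl (2E,4S,5R,6R,7R)-4,5-bis(benzyloxy)-7,8-dihydroxy-6-[(4-methoxybenzyl)oxy]oct-2-enoate | CCOC(=O)/C=C/[C@H](OCc1ccccc1)[C@@H](OCc1ccccc1)[C@H](OCc1ccc(OC)cc1)[C@H](O)CO | intermediate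
10 | ethyl (2E,4S,5R,6S)-4,5-bis(benzyloxy)-6-[(4-methoxybenzyl)oxy]-7-oxohept-2-enoate | CCOC(=O)/C=C/[C@H](OCc1ccccc1)[C@@H](OCc1ccccc1)[C@H](OCc1ccc(OC)cc1)C=O | intermediate
11 | ethyl (3S,4R,5R,6S)-3,4-bis(benzyloxy)-6-hydroxy-5-[(4-methoxybenzyl)oxy]cyclohex-1-ene-1-carboxylate | CCOC(=O)C1=C[C@H](OCc2ccccc2)[C@@H](OCc2ccccc2)[C@H](OCc2ccc(OC)cc2)[C@H]1O | intermediate
12 | (1S,4S,5R,6R)-4,5-bis(benzyloxy)-2-(hydroxymethyl)-6-[(4-methoxybenzyl)oxy]cyclohex-2-en-1-ol | OCC1=C[C@H](OCc2ccccc2)[C@@H](OCc2ccccc2)[C@H](OCc2ccc(OC)cc2)[C@H]1O | intermediate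
13 | benzoyl chloride | O=C(Cl)c1ccccc1 | starting material
14 | [(3S,4R,5R,6S)-3,4-bis(benzyloxy)-6-hydroxy-5-[(4-methoxybenzyl)oxy]cyclohex-1-en-1-yl]methyl benzoate | O=C(OCC1=C[C@H](OCc2ccccc2)[C@@H](OCc2ccccc2)[C@H](OCc2ccc(OC)cc2)[C@H]1O)c1ccccc1 | intermediate
15 | [(1R,2R,3R,4S,5R,6S)-4,5-bis(benzyloxy)-2-hydroxy-3-[(4-methoxybenzyl)oxy]-7-oxabicyclo[4.1.0]heptan-1-yl]methyl benzoate | COc1ccc(CO[C@H]2[C@H](OCc3ccccc3)[C@@H](OCc3ccccc3)[C@@H]4O[C@]4(COC(=O)c5ccccc5)[C@@H]2O)cc1 | intermediate
16 | [(1R,2R,3R,4S,5R,6S)-4,5-bis(benzyloxy)-2,3-dihydroxy-7-oxabicyclo[4.1.0]heptan-1-yl]methyl benzoate | O[C@H]1[C@H](OCc2ccccc2)[C@@H](OCc2ccccc2)[C@@H]3O[C@]3(COC(=O)c4ccccc4)[C@@H]1O | intermediate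
17 | acetic anhydride | CC(=O)OC(C)=O | starting material
18 | [(1S,2R,3S,4R,5R,6S)-2,3-bis(acetyloxy)-4,5-bis(benzyloxy)-7-oxabicyclo[4.1.0]heptan-1-yl]methyl benzoate | CC(=O)O[C@H]1[C@H](OCc2ccccc2)[C@@H](OCc2ccccc2)[C@@H]3O[C@]3(COC(=O)c4ccccc4)[C@@H]1OC(C)=O | intermediate
19 | [(1S,2R,3S,4R,5R,6S)-2,3-bis(acetyloxy)-4,5-dihydroxy-7-oxabicyclo[4.1.0]heptan-1-yl]methyl benzoate | CC(=O)O[C@H]1[C@H](O)[C@@H](O)[C@@H]2O[C@]2(COC(=O)c2ccccc2)[C@@H]1OC(C)=O | target

## Step count and least certain steps

Total step count: 13. Longest linear sequence: 13 steps (1 to 19).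

**Step 7 (key step).**
- What may go wrong: turnover with an enoate acceptor is slow, so base-mediated epimerisation at C3 or β-elimination of the C4 benzyloxy group may outrun ring closure. Facial selectivity at C2 may also be poor, because the chair with an axial alkoxide (the arrangement a Felkin-type analysis would favour) is not much higher in energy.
- Fallback, first leg (sets out from 10, returns at 11): the same bond is closed stoichiometrically. PhSLi (thiophenol, n-BuLi, THF, −78 °C) adds to C6 and the lithium ester enolate closes onto the aldehyde at low temperature. After an acetic acid quench this gives the β-hydroxy sulfide ethyl 3,4-bis(benzyloxy)-6-hydroxy-5-[(4-methoxybenzyl)oxy]-2-(phenylsulfanyl)cyclohexane-1-carboxylate F1. One equivalent of mCPBA at −78 °C gives the sulfoxide ethyl 3,4-bis(benzyloxy)-6-hydroxy-5-[(4-methoxybenzyl)oxy]-2-(phenylsulfinyl)cyclohexane-1-carboxylate F2. On warming in toluene, or with DBU by E1cB, F2 eliminates toward the acidic C1–H and gives 11.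
- Fallback, second leg (sets out from 14, returns to 14): if C2 comes out mixed on either path, the material is taken through steps 8 and 9 and oxidised with Dess–Martin periodinane to the enone [(3S,4R,5S)-3,4-bis(benzyloxy)-5-[(4-methoxybenzyl)oxy]-6-oxocyclohex-1-en-1-yl]methyl benzoate F3, which is common to both epimers. NaBH4/CeCl3·7H2O in methanol at −78 °C (Luche reduction) should then add hydride axially and return 14 with the equatorial, 2,3-trans hydroxyl.

**Step 10.**
- What may go wrong: the alkene carries three allylic C–O bonds and is electron-poor, so peracid epoxidation may be sluggish. Facial control may erode if the C2 hydroxyl sits pseudo-equatorial and directs only weakly.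
- Fallback (sets out from 12, returns at 15): reagent control replaces substrate control. Sharpless epoxidation of the primary allylic alcohol (Ti(OiPr)4, L-(+)-diethyl tartrate, t-BuOOH, 4 Å molecular sieves, CH2Cl2, −20 °C) should deliver oxygen to the face that also carries the C2 hydroxyl. The product is the epoxy diol (1R,2R,3R,4S,5R,6S)-4,5-bis(benzyloxy)-1-(hydroxymethyl)-3-[(4-methoxybenzyl)oxy]-7-oxabicyclo[4.1.0]heptan-2-ol F4, whose primary hydroxyl is benzoylated as in step 9 to give 15.

**Step 13.**
- What may go wrong: reductive or acid-induced opening of the oxirane on the palladium surface, slow cleavage of the two hindered benzyl ethers, and acetyl migration from O3 to O4 once the hydroxyls are free.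
- Fallback (sets out from 18, returns at 19): oxidative instead of reductive debenzylation. DDQ under visible-light irradiation in wet CH2Cl2 converts both benzyl ethers into hydrolysable oxocarbenium ions and leads directly to 19. No new isolated compound is formed.

**Step 11.**
- What may go wrong: the neighbouring free C2 hydroxyl may capture the benzylic cation as a cyclic arylidene acetal, which on further oxidation ends as an aryl ester.
- Fallback (sets out from 15, returns at 18): the two acylations are separated. 15 is acetylated at O2 (17, pyridine) to [(1S,2R,3S,4R,5R,6S)-2-(acetyloxy)-4,5-bis(benzyloxy)-3-[(4-methoxybenzyl)oxy]-7-oxabicyclo[4.1.0]heptan-1-yl]methyl benzoate F5. DDQ then frees O3 to give [(1S,2R,3S,4S,5R,6S)-2-(acetyloxy)-4,5-bis(benzyloxy)-3-hydroxy-7-oxabicyclo[4.1.0]heptan-1-yl]methyl benzoate F6, and a second acetylation gives 18.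

**Step 5.**
- What may go wrong: intramolecular conjugate addition of the freed secondary hydroxyl to the enoate on heating, which would close a tetrahydropyran and consume the acceptor.
- Fallback (sets out from 7, returns at 10): the acceptor is introduced only after the hydroxyls are gone. Methylenation of 7 (Ph3PCH3Br, KN(SiMe3)2, THF) gives (2R,3R,4R,5S)-4,5-bis(benzyloxy)-3-[(4-methoxybenzyl)oxy]hept-6-ene-1,2-diol F7. NaIO4 cleaves it to (2S,3R,4S)-3,4-bis(benzyloxy)-2-[(4-methoxybenzyl)oxy]hex-5-enal F8. Cross-metathesis with ethyl acrylate (second-generation Hoveyda–Grubbs catalyst, CH2Cl2, 40 °C) then gives 10.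

## Further compounds

F1 | step 7 | ethyl 3,4-bis(benzyloxy)-6-hydroxy-5-[(4-methoxybenzyl)oxy]-2-(phenylsulfanyl)cyclohexane-1-carboxylate (C3–C6 as in 11; C1 and C2 as formed) | CCOC(=O)C1C(Sc2ccccc2)[C@H](OCc2ccccc2)[C@@H](OCc2ccccc2)[C@H](OCc2ccc(OC)cc2)[C@H]1O
F2 | step 7 | ethyl 3,4-bis(benzyloxy)-6-hydroxy-5-[(4-methoxybenzyl)oxy]-2-(phenylsulfinyl)cyclohexane-1-carboxylate (C3–C6 as in 11; C1, C2 and sulfur as formed) | CCOC(=O)C1C(S(=O)c2ccccc2)[C@H](OCc2ccccc2)[C@@H](OCc2ccccc2)[C@H](OCc2ccc(OC)cc2)[C@H]1O
F3 | step 7 | [(3S,4R,5S)-3,4-bis(benzyloxy)-5-[(4-methoxybenzyl)oxy]-6-oxocyclohex-1-en-1-yl]methyl benzoate | O=C1C(COC(=O)c2ccccc2)=C[C@H](OCc2ccccc2)[C@@H](OCc2ccccc2)[C@@H]1OCc1ccc(OC)cc1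
F4 | step 10 | (1R,2R,3R,4S,5R,6S)-4,5-bis(benzyloxy)-1-(hydroxymethyl)-3-[(4-methoxybenzyl)oxy]-7-oxabicyclo[4.1.0]heptan-2-ol | COc1ccc(CO[C@H]2[C@H](OCc3ccccc3)[C@@H](OCc3ccccc3)[C@@H]4O[C@]4(CO)[C@@H]2O)cc1
F0 | step 13 | none | none
F5 | step 11 | [(1S,2R,3S,4R,5R,6S)-2-(acetyloxy)-4,5-bis(benzyloxy)-3-[(4-methoxybenzyl)oxy]-7-oxabicyclo[4.1.0]heptan-1-yl]methyl benzoate | COc1ccc(CO[C@H]2[C@H](OCc3ccccc3)[C@@H](OCc3ccccc3)[C@@H]4O[C@]4(COC(=O)c5ccccc5)[C@@H]2OC(C)=O)cc1
F6 | step 11 | [(1S,2R,3S,4S,5R,6S)-2-(acetyloxy)-4,5-bis(benzyloxy)-3-hydroxy-7-oxabicyclo[4.1.0]heptan-1-yl]methyl benzoate | O[C@H]1[C@H](OCc2ccccc2)[C@@H](OCc2ccccc2)[C@@H]3O[C@]3(COC(=O)c4ccccc4)[C@@H]1OC(C)=O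
F7 | step 5 | (2R,3R,4R,5S)-4,5-bis(benzyloxy)-3-[(4-methoxybenzyl)oxy]hept-6-ene-1,2-diol | C=C[C@H](OCc1ccccc1)[C@@H](OCc1ccccc1)[C@H](OCc1ccc(OC)cc1)[C@H](O)CO
F8 | step 5 | (2S,3R,4S)-3,4-bis(benzyloxy)-2-[(4-methoxybenzyl)oxy]hex-5-enal | C=C[C@H](OCc1ccccc1)[C@@H](OCc1ccccc1)[C@H](OCc1ccc(OC)cc1)C=O
A1 | alternative 1 | 4-hydroxy-4-(benzoyloxymethyl)cyclohexa-2,5-dien-1-one | O=C1C=CC(O)(COC(=O)c2ccccc2)C=C1
A2 | alternative 1 | cis-fused phenylboronate of the C1,C2-diol enone | O1B(c2ccccc2)O[C@@H]2CC(=O)C=C[C@]12COC(=O)c1ccccc1
A3 | alternative 2 | cyclohexa-1,3-diene with C2 hydroxyl, C3 tert-butyldimethylsilyl ether and C7 benzoate | O[C@H]1C(COC(=O)c2ccccc2)=CC=C[C@@H]1O[Si](C)(C)C(C)(C)C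
A4 | alternative 2 | C1,C4-endoperoxide (2,3-dioxabicyclo[2.2.2]octene) with C2 hydroxyl, C3 silyl ether and C7 benzoate | O1O[C@]2(COC(=O)c3ccccc3)[C@H](O)[C@@H](O[Si](C)(C)C(C)(C)C)[C@H]1C=C2
A5 | alternative 3 | 4,5-bis(benzyloxy)-3,6-bis[(4-methoxybenzyl)oxy]-2-{[(4-methoxybenzyl)oxy]methyl}thiepane 1,1-dioxide | O=S1(=O)C[C@H](OCc2ccc(OC)cc2)[C@@H](OCc2ccccc2)[C@H](OCc2ccccc2)[C@@H](OCc2ccc(OC)cc2)C1COCc1ccc(OC)cc1
A6 | alternative 3 | fully protected C7-branched cyclohexene (O2, O5, O7 4-methoxybenzyl; O3, O4 benzyl) | COc1ccc(COCC2=C[C@H](OCc3ccc(OC)cc3)[C@@H](OCc3ccccc3)[C@H](OCc3ccccc3)[C@H]2OCc2ccc(OC)cc2)cc1
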